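Lay the two earlier runs side by side before saying anything about the new flask.

| setting | north-east | south-east | flask |
|---|---|---|---|
| starting material | 10 mM | 40 mM | 20 mM |
| remark | run made earlier | run made earlier |  |
| time |  |  | 30 h |

| run | time / h | target / % | isomer of the product / % |
|---|---|---|---|
| north-east | 3.00 | 23.2 | 13.6 |
| north-east | 8.00 | 14.9 | 25.4 |
| north-east | 15.0 | 11.6 | 34.0 |
| north-east | 25.0 | 11.1 | 38.3 |
| south-east | 2.00 | 26.1 | 9.0 |
| south-east | 4.00 | 19.0 | 17.8 |
| south-east | 10.0 | 13.9 | 29.5 |
| south-east | 25.0 | 11.0 | 39.3 |

(each reading ± 1 percentage point)

- ratio of target to isomer of the product at 4.0 min
- ratio of target to isomer of the product at 80 min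
- ratio of target to isomer of the product at 30 h

- candidate steps: target <-> isomer of the product; starting material <-> target; starting material <-> dormant form; starting material <-> isomer of the product

Does the size of the charge matter? Not that the readings show. At 25.0 h the north-east run, charged with 10 mM, holds fractions 11.1 % of target and 38.3 % of isomer of the product. The south-east run, charged with 40 mM, holds 11.0 % and 39.3 %. That is first-order behaviour, so I reckon in fractions of the charge.

Which number do you carry to the new flask? Target over isomer of the product at the last readings, both runs pooled, comes to 0.285: the closing ratio.

But is it still moving? Somewhat. In the north-east run it reads 0.341 at 15.0 h and 0.290 at 25.0 h, with a scatter of 1 percentage point on a small target reading. So my own figure for 30 h is 0.285, perhaps a shade lower.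

And the minutes? The closing ratio is silent there. The first south-east reading, at 2.00 h, already gives 2.90, and nothing stands before it.

The forecast says 100, 4.8 and 0.26, the last a little below mine. Of its first number it says: “This is poorly determined, since no data cover burst speed”.

The flask gives 32.8, 4.47 and 0.294.

    target ⇌ isomer of the product (k = 0.163 /h)
    starting material ⇌ target (K = 0.580, k = 0.781 /h)
    starting material ⇌ dormant form (K = 1.40, k = 0.200 /h)
    starting material ⇌ isomer of the product (K = 2.20, k = 0.0185 /h)

The forecast's early ratio stands a factor 3.05 too high, while in this flask the closing ratio of 0.285 stands beside a computed 0.294 at 30 h. The largest single effect tried on the early ratio is the direct passing of starting material into isomer of the product, both ways, and it is not told here as the whole story: a run of this flask without that step gives 179 at 4.0 min, not 32.8.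

For the neighbour flask charged with 80 mM, the closing ratio, reckoned in fractions of the charge, gives 0.285 for 30 h. The computed ratio there at 30 h is 0.294.

The data stem from a simulated flask on assumed constants; scatter was added.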